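Minutes of a short meeting on the flask. The meeting took the elm run first: with 0.060 M of Vy charged, its highest Dw.Ux reading was 11.2%, at 3.00 min. The highest reading of the ash run, with 0.13 M of Vy charged, was 18.9%, at 1.50 min. Both had the flask's [Dw] and its ratio of phases.

| setting | elm | ash | flask |
|---|---|---|---|
| Dw | 0.081 M | 0.081 M | 0.081 M |
| Vy | 0.060 M | 0.13 M | 0.0891 M |
| remark | run made earlier | run made earlier |  |
| time |  |  | 10 min |
| volume of the second phase over the first |  |  | 2.0 |

| run | time / min | Dw.Ux / % | Dw / % |
|---|---|---|---|
| elm | 0.417 | 6.3 | 83.4 |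
| elm | 0.833 | 9.6 | 71.7 |
| elm | 1.50 | 10.5 | 55.7 |
| elm | 3.00 | 11.2 | 35.2 |
| elm | 6.00 | 8.7 | 16.8 |
| elm | 12.0 | 5.7 | 6.7 |
| ash | 0.417 | 12.0 | 75.2 |
| ash | 0.833 | 16.9 | 58.0 |
| ash | 1.50 | 18.9 | 37.9 |
| ash | 3.00 | 15.3 | 17.0 |
| ash | 6.00 | 9.8 | 4.8 |
| ash | 12.0 | 2.9 | 1.7 |

(standard deviation of a reading: 0.5 percentage points)

- in the second phase: Vy; everything else is in the first
- charges count per volume of the first phase; a concentration in a rate is the amount of a species over the volume of its own phase; every rate counts per litre of the first phase
- the numbers in the tables scatter by 0.5 percentage points (one standard deviation)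
- the earlier runs hold the two phases in the same ratio of volumes as the flask asked about

- when, up to 10 min, the flask holds most Dw.Ux
- the amount of Dw.Ux, in percent of the Dw charged, at that time
- earliest time at which at least nineteen twentieths of that best amount are there, in min
- latest time at which they still are, in min

The secretary proposed not to reckon the flask's peak afresh, but to take elm's reading as the large number and compute the correction for the extra Vy. From the two highest readings she kept 0.677 as the peak exponent, an apparent order: the change in ln(peak) per unit change in ln(charged [Vy]) at fixed charged [Dw] and phase ratio. The flask's charged [Vy] stands at 1.49 times elm's, so she multiplied elm's highest reading by 1.31 and put the flask's peak at 14.7%, a figure carrying the scatter of both readings.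

The forecaster then reported the ground of the forecast, “I interpolate on log Vy”, and gave 14.6% at 1.8 min, with the asked window running from 1.25 min to 2.8 min. The secretary noted that both figures rest on the same two runs, so their closeness checks neither.

The flask's Dw.Ux peaks at 14.7% at 1.73 min, and the asked window runs from 1.11 min to 2.72 min.

    Ux ⇌ Vy, rate k1*([Ux] - [Vy]/K1) per volume of the first phase (partition coefficient = 4.50, kL = 1.60 s⁻¹)
    Dw + Ux → Dw.Ux (k = 0.630 L mol⁻¹ s⁻¹)
    Ux + Dw.Ux → Ux.Dw.Ux (k = 0.650 L mol⁻¹ s⁻¹)
    2 Dw → Yx (k = 0.0180 L mol⁻¹ s⁻¹)
    Dw + Dw.Ux → Dw.Dw.Ux (k = 0.200 L mol⁻¹ s⁻¹)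

At that peak the flask holds 23.2% of the charged Dw as Dw.Dw.Ux, each counted with both its Dw, which is more than it holds as Dw.Ux. Taking the peak exponent on the ratio of charged [Vy] to charged [Dw], an assumption of this reckoning, the flask's peak scales to 10.1% for the neighbour flask with 0.14 M of Dw, and that neighbour gives 9.72%.

The readings are calculated from invented constants, and the scatter is random.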